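# Miyabenol A by iterative de novo construction of the benzo rings from three alkynes

## The problem

Miyabenol A (34) is a resveratrol tetramer built from three 2,3-trans-2-(4-hydroxyphenyl)-2,3-dihydrobenzofuran units joined head to tail. C3 of unit 1 is bonded to C4 of unit 2, C3 of unit 2 to C4 of unit 3, C3 of unit 3 carries the 3,5-dihydroxyphenyl ring D, and C4 of unit 1 carries the (E)-4-hydroxystyryl group. The six stereocentres form three trans pairs: (2R,3R) in units 1 and 3, (2S,3S) in unit 2. Within a unit one centre can set the other, but the units are joined only by C(sp3)–aryl single bonds, so no unit can be trusted to set the next and each pair needs its own source of absolute configuration, of alternating sense. Each benzo ring is a 1,2,3,5-tetrasubstituted benzene whose most crowded carbon, C3a, lies between C4 and C7a. That is where two units meet, and it is the position that substitution chemistry on a resorcinol reaches worst. The fragile parts are the nine phenols, the benzylic C2–O bonds para to an oxygenated aryl group (ionisation under acid opens or epimerises the ring), and the stilbene, which isomerises in light and, once protonated, is attacked by the electron-rich C5 of unit 2. The enabling feature is the substitution pattern of ring A (the benzo ring of unit 1): O1 on C7a and the hydroxyl on C6 are meta, and C3a and C4 are adjacent. Ring A therefore divides into three two-carbon pieces, C3a–C4, C5–C6 and C7–C7a, that is an alkyne on C3 and two ynol ethers, one of them already tied to the oxygen on C2. The same pattern recurs in units 2 and 3, so a solution for ring A solves the whole skeleton, provided the C4 substituent it installs is a formyl group from which the next unit can grow.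

## Retrosynthesis

**Phenols.** The nine O–alkyl bonds of 34 are cut last, giving the hexamethyl triethyl ether 33. Methyl ethers are chosen for the rings that arrive as aldehydes or phosphonate. The three C6 oxygens must be ethyl because ethoxyacetylene (11) is the commercial ynol ether known to behave in cyclotrimerisation. The forward reaction must cleave primary alkyl aryl ethers without ionising C2–O or cyclising onto the stilbene. BCl3 with iodide at low temperature is chosen over hot or strongly protic methods for that reason.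

**Stilbene.** The C=C bond of 33 is cut to aldehyde 31 and phosphonate 32 (Horner–Wadsworth–Emmons). Carrying the styryl group through the last cycle as an enyne on the alkyne was considered and set aside on four grounds:
- the propargylic mesylate would be conjugated through the enyne with a 4-methoxyphenyl group and would ionise;
- the enyne would face n-BuLi;
- a flat styryl group offers less steric bias in the ring-forming step than a branched acetal;
- a late olefination leaves the option of dealkylating before the acid-sensitive alkene exists.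

The price is one step. The gain is that all three cycles become chemically identical.

**Ring A and its furan (key disconnection).** Aldehyde 31 comes from acetal 30. In 30 the C3a–C7a, C4–C5 and C6–C7 bonds are cut, which opens ring A and the dihydrofuran of unit 1 together and leads to diyne 29 and ethoxyacetylene 11. The neighbouring cuts (aryl C–O coupling at C7a, or Friedel–Crafts bond formation at C3a of a finished resorcinol) keep the hindered arene and must force a bond at its worst position. This cut removes the arene altogether. Precursor 29 is acyclic at unit 1, and its two new stereocentres are already in place. The forward reaction must deliver one regiochemistry of alkyne insertion at room temperature and must leave C2 and C3 alone.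

**Ynol ether.** The O–C(sp) bond of 29 is cut to the secondary alcohol 26. The trichloroethylene route makes alkynyl ethers of secondary alcohols in one flask. It is asked to tolerate an acetal and a benzylic, propargylic C–H.

**C2–C3 bond.** Alcohol 26 is cut between its two stereocentres into 4-methoxybenzaldehyde (5) and propargylic mesylate 24, made from alcohol 23. Palladium-catalysed, indium-mediated propargylation forms this bond with chirality transfer. C3 takes its configuration from the carbinol of 23 with inversion, and C2 is set anti to it in a cyclic transition state. Both centres of a unit thus derive from one carbinol, independently of the units already present. An aldol- or epoxide-based construction would instead have to fight substrate bias.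

**C3–C(sp) bond.** Alcohol 23 is cut to aldehyde 22 and 3,3-diethoxypropyne (2) by catalytic asymmetric alkynylation, the only catalyst-controlled stereochemical event of a cycle. Alkyne 2 brings the carbon that later becomes the C4 formyl group. The sense of each unit is chosen by the BINOL enantiomer.

**Iteration.** Aldehyde 22 has the same form as 31, so the same five operations are repeated:
- 22 from diyne 20 and 11; 20 from alcohol 17; 17 from mesylate 15 and 5; 15 from alcohol 14; 14 from aldehyde 13 and 2;
- 13 from diyne 10 and 11; 10 from alcohol 7; 7 from mesylate 4 and 5; 4 from alcohol 3; 3 from 3,5-dimethoxybenzaldehyde (1) and 2.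

The formyl carbon of each aldehyde becomes C3 of the next unit. The commercial materials are 1, 2, 5, 11 and 32.

## Roads not taken

**Alternative 1:** conjunctive cross-coupling.
- Cut: in unit 3, the C3–ring D bond and the C2–anisyl bond together, across the alkene of the ring-C (E)-alkenyl pinacol boronate A1.
- Forward key step: the ate complex of A1 with 4-methoxyphenyllithium A2 meets the arylpalladium from 3,5-dimethoxyphenyl triflate A3 under Pd(OAc)2/MandyPhos. The aryl group adds to the alkene carbon remote from boron while the anisyl group migrates from boron to carbon. The product is boronic ester A4, with both centres set by the ligand and the C–B bond placed for an invertive closure to the trans ring.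
- Merits: a catalytic, enantioselective, known reaction class; three different aryl groups from three simple modules; a preformed ring C, so no regiochemical question.
- Weak points for this target: no ring closes. A1 is a 2,6-disubstituted styrenyl boronate, so direct Suzuki transfer competes. The invertive C–O closure is at a 4-methoxybenzylic carbon. Ring C carries a benzyloxy group where the target needs the C4–C bond to the next unit, so each iteration needs a cross-coupling at a hindered triflate and a new, bulkier alkenyl boronate.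
- Comparison: this road is better in precedent, since its key step is known and that of the chosen plan is not. Against that, the chosen plan makes the arene with its C4 carbon in place, closes two rings in the same step, forms no stereocentre in the unproven step, and tests that step at step 5 on simple material.

**Alternative 2:** ring contraction of a chiral-pool flavanone.
- Cut: the C3–C3a bond of unit 2, traced back to the C4–C4a bond of a chromanone.
- Forward key step: protected (2S)-naringenin A5 (5-O-benzyl, 7,4′-di-O-methyl) with PhI(OAc)2 and H2SO4 in trimethyl orthoformate undergoes enol ether formation, iodination at C3 and 1,2-shift of the aryl carbon. The product is the trans methyl 2-aryl-2,3-dihydrobenzofuran-3-carboxylate A6.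
- Merits: the (S) configuration at C2 of unit 2 comes free from a commodity; the oxidative aryl shift is a known reaction of flavanones; the route to A6 is very short.
- Weak points: A6 is only the central unit. C3 carries an ester where the target needs a bond to C4 of unit 3, and C4 carries a benzyloxy group where it needs a bond to C3 of unit 1. Both neighbouring units must still be built, by other means. The pool supplies only the (2S) series, while units 1 and 3 are of the opposite sense. The flavanone can racemise through its chalcone under the acidic conditions.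
- Comparison: for unit 2 alone this road is shorter and better precedented than the ten steps to 22. The chosen plan sets against it one set of operations that serves all three units, with the sense chosen by the ligand.

**Alternative 3:** triple decarboxylative arylation.
- Cut: the three C2–aryl bonds at once.
- Forward key step: the tris(3-aryl-2,3-dihydrobenzofuran-2-carboxylic acid) A7 and three equivalents of 4-iodoanisole A8 couple under light with Ir[dF(CF3)ppy]2(dtbbpy)PF6 and NiCl2(dme)/4,4′-di-tert-butyl-2,2′-bipyridine, with loss of three CO2, to give the octamethyl ether A9 (benzyloxy at C4 of unit 1).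
- Merits: high convergence in the last stage; a robust, known coupling of α-oxy acids; the C3 substituents can steer each new aryl group trans.
- Weak points: three stereocentres are made in one step under substrate control alone, and any leakage multiplies over eight possible diastereomers. A7 already contains the whole tris(dihydrobenzofuran) skeleton with its three C3 centres of alternating sense, so the hard part is only moved earlier. The benzyloxy group of A9 must still be turned into the styryl group by way of a hindered triflate.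
- Comparison: its key step is known and its endgame is more convergent. The chosen plan sets against this that skeleton and stereochemistry are solved together and that each trans pair is fixed by chirality transfer before any ring is made.

Key step: step 15

## Route

Assumption: the titanium–BINOL alkynylation is taken to follow its usual sense with aryl aldehydes ((R)-BINOL delivering to the Re face) and the allenylindium addition to proceed with net inversion at the mesylate carbon; MTPA esters of 3 and the H2–H3 coupling and NOE pattern of 13 would confirm both before material is committed.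

Abbreviations used in names:
- Bf-3 = (2R,3R)-3-(3,5-dimethoxyphenyl)-6-ethoxy-2-(4-methoxyphenyl)-2,3-dihydro-1-benzofuran-4-yl
- Bf-23 = (2S,3S)-3-(Bf-3)-6-ethoxy-2-(4-methoxyphenyl)-2,3-dihydro-1-benzofuran-4-yl

Step 1
Reactants: 1 3,5-dimethoxybenzaldehyde; 2 3,3-diethoxyprop-1-yne
Product: 3 (1S)-1-(3,5-dimethoxyphenyl)-4,4-diethoxybut-2-yn-1-ol
Conditions: 2 (3 equiv), Et2Zn, Cy2NH (cat.), (R)-BINOL (40 mol%), Et2O, rt; Ti(OiPr)4; then 1, rt
Reagents that add atoms: none
Why: Titanium–BINOL-mediated enantioselective addition of an alkynylzinc reagent to an aryl aldehyde; (R)-BINOL is expected to deliver the alkynyl group to the Re face and so set the (S)-carbinol, and the diethyl acetal is inert to the mild Lewis acid.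

Step 2
Reactants: 3 (1S)-1-(3,5-dimethoxyphenyl)-4,4-diethoxybut-2-yn-1-ol
Product: 4 (1S)-1-(3,5-dimethoxyphenyl)-4,4-diethoxybut-2-yn-1-yl methanesulfonate
Conditions: MsCl, Et3N, CH2Cl2, −78 to −20 °C; used crude
Reagents that add atoms: methanesulfonyl chloride, CS(=O)(=O)Cl
Why: Sulfonylation of a secondary alcohol at oxygen, which leaves the stereocentre untouched; the meta-methoxy groups and the acetal-bearing alkyne do not stabilise a propargylic cation, so the mesylate should last long enough to be used directly.

Step 3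
Reactants: 4 (1S)-1-(3,5-dimethoxyphenyl)-4,4-diethoxybut-2-yn-1-yl methanesulfonate; 5 4-methoxybenzaldehyde
Product: 7 (1R,2R)-2-(3,5-dimethoxyphenyl)-5,5-diethoxy-1-(4-methoxyphenyl)pent-3-yn-1-ol, via (aR)-allenylindium iodide mesylate 6 (not isolated)
Conditions: Pd(dppf)Cl2 (5 mol%), InI, THF–HMPA (3:1), rt
Reagents that add atoms: none
Why: Palladium-catalysed, indium-mediated propargylation: zerovalent palladium displaces the mesylate anti in an SN2′ sense, InI takes over the allenyl group as the trivalent allenylindium 6, and 6 adds to the aldehyde through a cyclic SE2′ transition state. The new bond at C2 forms with net inversion of the carbinol carbon (chirality transfer) and the two aryl groups avoid each other in the cyclic array, which gives the anti (1R,2R) alcohol that maps onto the trans ring.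

Step 4
Reactants: 7 (1R,2R)-2-(3,5-dimethoxyphenyl)-5,5-diethoxy-1-(4-methoxyphenyl)pent-3-yn-1-ol
Product: 10 (1R,2R)-2-(3,5-dimethoxyphenyl)-5,5-diethoxy-1-(ethynyloxy)-1-(4-methoxyphenyl)pent-3-yne, via (E)-1,2-dichlorovinyl ether 8 (not isolated), via lithium alkynyl ether 9 (not isolated)
Conditions: KH, THF, 0 °C; Cl2C=CHCl, −78 °C to rt; n-BuLi, −78 °C; MeOH, −78 °C; kept cold
Reagents that add atoms: trichloroethylene, ClC=C(Cl)Cl
Why: Alkynyl ether synthesis by the trichloroethylene route: the potassium alkoxide adds to dichloroacetylene formed in the flask to give 8, and n-BuLi effects elimination and chlorine–lithium exchange to 9, which is protonated. Neither stereocentre is involved; the product is handled cold because benzylic alkynyl ethers rearrange on warming.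

Step 5
Reactants: 10 (1R,2R)-2-(3,5-dimethoxyphenyl)-5,5-diethoxy-1-(ethynyloxy)-1-(4-methoxyphenyl)pent-3-yne; 11 ethoxyacetylene
Product: 13 (2R,3R)-3-(3,5-dimethoxyphenyl)-6-ethoxy-2-(4-methoxyphenyl)-2,3-dihydro-1-benzofuran-4-carbaldehyde, via diethyl acetal 12 (not isolated)
Conditions: [Rh(cod)2]BF4/(R)-H8-BINAP (5 mol%, H2-activated), 11 (5 equiv), CH2Cl2, rt, slow addition of 10; then 1 M HCl, THF, rt
Reagents that add atoms: water, O
Why: Proposed new method: a cationic monovalent rhodium–bisphosphine complex should couple the two alkynes of 10 oxidatively to a bicyclic rhodacyclopentadiene (C3a–C7a bond, five-membered oxygen ring), insert 11 with its oxygen-bearing carbon next to the unsubstituted C7 and eliminate reductively to the benzene ring, after which dilute acid in the same flask hydrolyses the acetal; the closest known reactions are rhodium-catalysed (2+2+2) cyclotrimerisations of 1,6-diynes with monoalkynes, alkynyl ethers included, and of ynamide-tethered diynes to indolines, and no stereocentre is formed or touched.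

Step 6
Reactants: 13 (2R,3R)-3-(3,5-dimethoxyphenyl)-6-ethoxy-2-(4-methoxyphenyl)-2,3-dihydro-1-benzofuran-4-carbaldehyde; 2 3,3-diethoxyprop-1-yne
Product: 14 (1S)-1-(Bf-3)-4,4-diethoxybut-2-yn-1-ol
Conditions: 2 (3 equiv), Et2Zn, Cy2NH (cat.), (S)-BINOL (40 mol%), Et2O, rt; Ti(OiPr)4; then 13, rt
Reagents that add atoms: none
Why: The titanium–BINOL alkynylation of step 1, now with (S)-BINOL for Si-face delivery because unit 2 has the opposite sense. The reaction is catalyst-controlled, the resident (2R,3R) unit being an ortho substituent on the aryl aldehyde, and should give the (1S)-carbinol.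

Step 7
Reactants: 14 (1S)-1-(Bf-3)-4,4-diethoxybut-2-yn-1-ol
Product: 15 (1S)-1-(Bf-3)-4,4-diethoxybut-2-yn-1-yl methanesulfonate
Conditions: MsCl, Et3N, CH2Cl2, −78 to −20 °C; used crude
Reagents that add atoms: methanesulfonyl chloride, CS(=O)(=O)Cl
Why: O-Sulfonylation without change at carbon; the benzo ring carries its two oxygens meta to the carbinol carbon, so the mesylate is no more ionisable than 4.

Step 8
Reactants: 15 (1S)-1-(Bf-3)-4,4-diethoxybut-2-yn-1-yl methanesulfonate; 5 4-methoxybenzaldehyde
Product: 17 (1S,2R)-2-(Bf-3)-5,5-diethoxy-1-(4-methoxyphenyl)pent-3-yn-1-ol, via (aS)-allenylindium iodide mesylate 16 (not isolated)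
Conditions: Pd(dppf)Cl2 (5 mol%), InI, THF–HMPA (3:1), rt
Reagents that add atoms: none
Why: Palladium-catalysed, indium-mediated propargylation as in step 3: anti SN2′ palladation, transmetalation to 16 and cyclic SE2′ addition to 5 transfer the carbinol configuration to C2 with net inversion and set C1 anti to it. Both new centres derive from the carbinol of 14 and not from the stereocentres of Bf-3.

Step 9
Reactants: 17 (1S,2R)-2-(Bf-3)-5,5-diethoxy-1-(4-methoxyphenyl)pent-3-yn-1-ol
Product: 20 (1S,2R)-2-(Bf-3)-5,5-diethoxy-1-(ethynyloxy)-1-(4-methoxyphenyl)pent-3-yne, via (E)-1,2-dichlorovinyl ether 18 (not isolated), via lithium alkynyl ether 19 (not isolated)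
Conditions: KH, THF, 0 °C; Cl2C=CHCl, −78 °C to rt; n-BuLi, −78 °C; MeOH, −78 °C; kept cold
Reagents that add atoms: trichloroethylene, ClC=C(Cl)Cl
Why: Trichloroethylene route to the alkynyl ether as in step 4 (alkoxide addition to dichloroacetylene, then elimination and chlorine–lithium exchange); the aryl ethers and the acetal are inert to KH and to n-BuLi at −78 °C, and no stereocentre is involved.

Step 10
Reactants: 20 (1S,2R)-2-(Bf-3)-5,5-diethoxy-1-(ethynyloxy)-1-(4-methoxyphenyl)pent-3-yne; 11 ethoxyacetylene
Product: 22 (2S,3S)-3-(Bf-3)-6-ethoxy-2-(4-methoxyphenyl)-2,3-dihydro-1-benzofuran-4-carbaldehyde, via diethyl acetal 21 (not isolated)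
Conditions: [Rh(cod)2]BF4/(R)-H8-BINAP (5 mol%, H2-activated), 11 (5 equiv), CH2Cl2, rt, slow addition of 20; then 1 M HCl, THF, rt
Reagents that add atoms: water, O
Why: Proposed new method: as in step 5, oxidative coupling of the ynol ether and the internal alkyne at monovalent rhodium should close the oxygen ring of unit 2 as a rhodacyclopentadiene, and regioselective insertion of 11 (ethoxy-bearing carbon next to C7–H, away from the branched acetal on C4) followed by reductive elimination should give the benzo ring, the acetal then being hydrolysed in the same flask; the closest known reaction type is the rhodium-catalysed (2+2+2) cyclotrimerisation of 1,6-diynes with alkynyl ethers, and no stereocentre is formed.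

Step 11
Reactants: 22 (2S,3S)-3-(Bf-3)-6-ethoxy-2-(4-methoxyphenyl)-2,3-dihydro-1-benzofuran-4-carbaldehyde; 2 3,3-diethoxyprop-1-yne
Product: 23 (1R)-1-(Bf-23)-4,4-diethoxybut-2-yn-1-ol
Conditions: 2 (3 equiv), Et2Zn, Cy2NH (cat.), (R)-BINOL (40 mol%), Et2O, rt; Ti(OiPr)4; then 22, rt
Reagents that add atoms: none
Why: Titanium–BINOL alkynylation with (R)-BINOL for Re-face delivery, giving the (1R)-carbinol that unit 1 requires; the catalyst is expected to override the resident units, and the descriptor differs from that of 3 only because the aryl group now outranks the alkynyl group.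

Step 12
Reactants: 23 (1R)-1-(Bf-23)-4,4-diethoxybut-2-yn-1-ol
Product: 24 (1R)-1-(Bf-23)-4,4-diethoxybut-2-yn-1-yl methanesulfonate
Conditions: MsCl, Et3N, CH2Cl2, −78 to −20 °C; used crude
Reagents that add atoms: methanesulfonyl chloride, CS(=O)(=O)Cl
Why: O-Sulfonylation with retention at carbon; the acetal on the alkyne and the meta-dioxygenated aryl group keep the mesylate from ionising, which a conjugated enyne substituent would not.

Step 13
Reactants: 24 (1R)-1-(Bf-23)-4,4-diethoxybut-2-yn-1-yl methanesulfonate; 5 4-methoxybenzaldehyde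
Product: 26 (1R,2S)-2-(Bf-23)-5,5-diethoxy-1-(4-methoxyphenyl)pent-3-yn-1-ol, via (aR)-allenylindium iodide mesylate 25 (not isolated)
Conditions: Pd(dppf)Cl2 (5 mol%), InI, THF–HMPA (3:1), rt
Reagents that add atoms: none
Why: Palladium-catalysed, indium-mediated propargylation: anti SN2′ palladation, transmetalation to 25 and cyclic SE2′ addition to 5 set C2 with net inversion of the carbinol of 24 and C1 anti to it. The two stereocentres of unit 1 are fixed here, by chirality transfer, before any ring of unit 1 exists.

Step 14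
Reactants: 26 (1R,2S)-2-(Bf-23)-5,5-diethoxy-1-(4-methoxyphenyl)pent-3-yn-1-ol
Product: 29 (1R,2S)-2-(Bf-23)-5,5-diethoxy-1-(ethynyloxy)-1-(4-methoxyphenyl)pent-3-yne, via (E)-1,2-dichlorovinyl ether 27 (not isolated), via lithium alkynyl ether 28 (not isolated)
Conditions: KH, THF, 0 °C; Cl2C=CHCl, −78 °C to rt; n-BuLi, −78 °C; MeOH, −78 °C; kept cold
Reagents that add atoms: trichloroethylene, ClC=C(Cl)Cl
Why: Trichloroethylene route to the alkynyl ether as in steps 4 and 9; the oxygen is alkynylated without change at C1 or C2, and the diyne is taken on at once because of its thermal lability.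

Step 15
Reactants: 29 (1R,2S)-2-(Bf-23)-5,5-diethoxy-1-(ethynyloxy)-1-(4-methoxyphenyl)pent-3-yne; 11 ethoxyacetylene
Product: 30 (2R,3R)-4-(diethoxymethyl)-3-(Bf-23)-6-ethoxy-2-(4-methoxyphenyl)-2,3-dihydro-1-benzofuran
Conditions: [Rh(cod)2]BF4/(R)-H8-BINAP (5–10 mol%, H2-activated), 11 (5 equiv), CH2Cl2, rt, slow addition of 29
Reagents that add atoms: none
Why: Proposed new method: a cationic monovalent rhodium–bisphosphine fragment should bind both alkynes of the 1,6-diyne 29 and couple them oxidatively to a rhodacyclopentadiene, which makes the C3a–C7a bond; the closest known reaction type is the [Rh(cod)2]BF4/bisphosphine-catalysed (2+2+2) cyclotrimerisation of 1,6-diynes with monoalkynes, alkynyl ethers among them, and of ynamide-tethered diynes to indolines, but not of a diyne tethered through a benzylic alkynyl ether. The dihydrofuran ring closes in this oxidative coupling as the five-membered ring fused to the metallacycle, the three-atom C3–C2–O tether being the ideal length. Ring A closes when 11 inserts into the Rh–C7 bond (or adds across the metallacycle in a (4+2) sense) and the seven-membered rhodacycle eliminates reductively, forming C6–C7 and C4–C5. No stereocentre is formed, and C2 and C3, set in step 13, are in no bond that changes. The step needs regioselectivity, the oxygen-bearing carbon of 11 next to C7, and the substrate secures it by steric contrast: C7 carries only hydrogen while C4 carries the branched diethoxymethyl group, so the ethoxy group ends up meta to that group and to O1. It needs chemoselectivity for the cross reaction over homo-trimerisation of 11 or dimerisation of 29, which slow addition of 29 to the catalyst and an excess of volatile 11 secure. It needs mildness, since the benzylic alkynyl ether would rearrange sigmatropically on heating, and the cationic catalyst turns over at room temperature. Steps 5 and 10 test all three demands on smaller relatives of 29 with the same acetal on C4.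

Step 16
Reactants: 30 (2R,3R)-4-(diethoxymethyl)-3-(Bf-23)-6-ethoxy-2-(4-methoxyphenyl)-2,3-dihydro-1-benzofuran
Product: 31 (2R,3R)-3-(Bf-23)-6-ethoxy-2-(4-methoxyphenyl)-2,3-dihydro-1-benzofuran-4-carbaldehyde
Conditions: 1 M HCl, THF, rt
Reagents that add atoms: water, O
Why: Acid-catalysed hydrolysis of an aryl aldehyde diethyl acetal, which is far faster under dilute acid than ionisation of the C2–O bonds; no stereocentre is touched.

Step 17
Reactants: 31 (2R,3R)-3-(Bf-23)-6-ethoxy-2-(4-methoxyphenyl)-2,3-dihydro-1-benzofuran-4-carbaldehyde; 32 diethyl (4-methoxybenzyl)phosphonate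
Product: 33 miyabenol A hexamethyl triethyl ether
Conditions: 32, KOtBu, THF, 0 °C to rt, dark
Reagents that add atoms: none
Why: Horner–Wadsworth–Emmons olefination with a benzylic phosphonate, which should give the (E)-stilbene; 31 has no enolisable position and the methine hydrogens at C3 are not acidic enough to be at risk.

Step 18
Reactants: 33 miyabenol A hexamethyl triethyl ether
Product: 34 miyabenol A
Conditions: BCl3, n-Bu4NI, CH2Cl2, −78 °C to rt, dark; aqueous NaHCO3 work-up
Reagents that add atoms: none
Why: Lewis acid-assisted SN2 dealkylation of primary alkyl aryl ethers: BCl3 binds each ether oxygen and iodide removes methyl or ethyl as the alkyl iodide at low temperature. These conditions are milder than protic or hot alternatives toward the C2–O bonds and the stilbene, and the six stereocentres are not involved.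

## Compound list

1 | 3,5-dimethoxybenzaldehyde | COc1cc(OC)cc(C=O)c1 | starting material
2 | 3,3-diethoxyprop-1-yne | CCOC(OCC)C#C | starting material
3 | (1S)-1-(3,5-dimethoxyphenyl)-4,4-diethoxybut-2-yn-1-ol | CCOC(OCC)C#C[C@H](c1cc(OC)cc(OC)c1)O | intermediate
4 | (1S)-1-(3,5-dimethoxyphenyl)-4,4-diethoxybut-2-yn-1-yl methanesulfonate | CCOC(OCC)C#C[C@H](c1cc(OC)cc(OC)c1)OS(C)(=O)=O | intermediate
5 | 4-methoxybenzaldehyde | COc1ccc(C=O)cc1 | starting material
6 | (aR)-[4-(3,5-dimethoxyphenyl)-1,1-diethoxybuta-2,3-dien-2-yl]indium iodide methanesulfonate (trivalent indium, formed in the flask) | CCOC(OCC)C([In](I)OS(C)(=O)=O)=[C@]=C(c1cc(OC)cc(OC)c1)[H] | intermediate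
7 | (1R,2R)-2-(3,5-dimethoxyphenyl)-5,5-diethoxy-1-(4-methoxyphenyl)pent-3-yn-1-ol | CCOC(OCC)C#C[C@@H](c1cc(OC)cc(OC)c1)[C@H](c1ccc(OC)cc1)O | intermediate
8 | (E)-1,2-dichlorovinyl ether of 7 (formed in the flask) | CCOC(OCC)C#C[C@@H](c1cc(OC)cc(OC)c1)[C@H](c1ccc(OC)cc1)O/C(Cl)=C\Cl | intermediate
9 | lithioethynyl ether of 7 (formed in the flask) | CCOC(OCC)C#C[C@@H](c1cc(OC)cc(OC)c1)[C@H](c1ccc(OC)cc1)OC#C[Li] | intermediate
10 | (1R,2R)-2-(3,5-dimethoxyphenyl)-5,5-diethoxy-1-(ethynyloxy)-1-(4-methoxyphenyl)pent-3-yne | CCOC(OCC)C#C[C@@H](c1cc(OC)cc(OC)c1)[C@H](c1ccc(OC)cc1)OC#C | intermediate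
11 | ethoxyacetylene | CCOC#C | starting material
12 | (2R,3R)-4-(diethoxymethyl)-3-(3,5-dimethoxyphenyl)-6-ethoxy-2-(4-methoxyphenyl)-2,3-dihydro-1-benzofuran (formed in the flask) | CCOC(OCC)c1cc(OCC)cc2c1[C@@H](c1cc(OC)cc(OC)c1)[C@H](c1ccc(OC)cc1)O2 | intermediate
13 | (2R,3R)-3-(3,5-dimethoxyphenyl)-6-ethoxy-2-(4-methoxyphenyl)-2,3-dihydro-1-benzofuran-4-carbaldehyde | O=Cc1cc(OCC)cc2c1[C@@H](c1cc(OC)cc(OC)c1)[C@H](c1ccc(OC)cc1)O2 | intermediate
14 | (1S)-1-(Bf-3)-4,4-diethoxybut-2-yn-1-ol | CCOC(OCC)C#C[C@@H](c1cc(OCC)cc2c1[C@@H](c1cc(OC)cc(OC)c1)[C@H](c1ccc(OC)cc1)O2)O | intermediate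
15 | (1S)-1-(Bf-3)-4,4-diethoxybut-2-yn-1-yl methanesulfonate | CCOC(OCC)C#C[C@@H](c1cc(OCC)cc2c1[C@@H](c1cc(OC)cc(OC)c1)[C@H](c1ccc(OC)cc1)O2)OS(C)(=O)=O | intermediate
16 | (aS)-[4-(Bf-3)-1,1-diethoxybuta-2,3-dien-2-yl]indium iodide methanesulfonate (trivalent indium, formed in the flask) | CCOC(OCC)C([In](I)OS(C)(=O)=O)=[C@@]=C(c1cc(OCC)cc2c1[C@@H](c1cc(OC)cc(OC)c1)[C@H](c1ccc(OC)cc1)O2)[H] | intermediate
17 | (1S,2R)-2-(Bf-3)-5,5-diethoxy-1-(4-methoxyphenyl)pent-3-yn-1-ol | CCOC(OCC)C#C[C@H](c1cc(OCC)cc2c1[C@@H](c1cc(OC)cc(OC)c1)[C@H](c1ccc(OC)cc1)O2)[C@@H](c1ccc(OC)cc1)O | intermediate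
18 | (E)-1,2-dichlorovinyl ether of 17 (formed in the flask) | CCOC(OCC)C#C[C@H](c1cc(OCC)cc2c1[C@@H](c1cc(OC)cc(OC)c1)[C@H](c1ccc(OC)cc1)O2)[C@@H](c1ccc(OC)cc1)O/C(Cl)=C\Cl | intermediate
19 | lithioethynyl ether of 17 (formed in the flask) | CCOC(OCC)C#C[C@H](c1cc(OCC)cc2c1[C@@H](c1cc(OC)cc(OC)c1)[C@H](c1ccc(OC)cc1)O2)[C@@H](c1ccc(OC)cc1)OC#C[Li] | intermediate
20 | (1S,2R)-2-(Bf-3)-5,5-diethoxy-1-(ethynyloxy)-1-(4-methoxyphenyl)pent-3-yne | CCOC(OCC)C#C[C@H](c1cc(OCC)cc2c1[C@@H](c1cc(OC)cc(OC)c1)[C@H](c1ccc(OC)cc1)O2)[C@@H](c1ccc(OC)cc1)OC#C | intermediate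
21 | (2S,3S)-4-(diethoxymethyl)-3-(Bf-3)-6-ethoxy-2-(4-methoxyphenyl)-2,3-dihydro-1-benzofuran (formed in the flask) | CCOC(OCC)c1cc(OCC)cc2c1[C@H](c1cc(OCC)cc3c1[C@@H](c1cc(OC)cc(OC)c1)[C@H](c1ccc(OC)cc1)O3)[C@@H](c1ccc(OC)cc1)O2 | intermediate
22 | (2S,3S)-3-(Bf-3)-6-ethoxy-2-(4-methoxyphenyl)-2,3-dihydro-1-benzofuran-4-carbaldehyde | O=Cc1cc(OCC)cc2c1[C@H](c1cc(OCC)cc3c1[C@@H](c1cc(OC)cc(OC)c1)[C@H](c1ccc(OC)cc1)O3)[C@@H](c1ccc(OC)cc1)O2 | intermediate
23 | (1R)-1-(Bf-23)-4,4-diethoxybut-2-yn-1-ol | CCOC(OCC)C#C[C@H](c1cc(OCC)cc2c1[C@H](c1cc(OCC)cc3c1[C@@H](c1cc(OC)cc(OC)c1)[C@H](c1ccc(OC)cc1)O3)[C@@H](c1ccc(OC)cc1)O2)O | intermediate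
24 | (1R)-1-(Bf-23)-4,4-diethoxybut-2-yn-1-yl methanesulfonate | CCOC(OCC)C#C[C@H](c1cc(OCC)cc2c1[C@H](c1cc(OCC)cc3c1[C@@H](c1cc(OC)cc(OC)c1)[C@H](c1ccc(OC)cc1)O3)[C@@H](c1ccc(OC)cc1)O2)OS(C)(=O)=O | intermediate
25 | (aR)-[4-(Bf-23)-1,1-diethoxybuta-2,3-dien-2-yl]indium iodide methanesulfonate (trivalent indium, formed in the flask) | CCOC(OCC)C([In](I)OS(C)(=O)=O)=[C@]=C(c1cc(OCC)cc2c1[C@H](c1cc(OCC)cc3c1[C@@H](c1cc(OC)cc(OC)c1)[C@H](c1ccc(OC)cc1)O3)[C@@H](c1ccc(OC)cc1)O2)[H] | intermediate
26 | (1R,2S)-2-(Bf-23)-5,5-diethoxy-1-(4-methoxyphenyl)pent-3-yn-1-ol | CCOC(OCC)C#C[C@@H](c1cc(OCC)cc2c1[C@H](c1cc(OCC)cc3c1[C@@H](c1cc(OC)cc(OC)c1)[C@H](c1ccc(OC)cc1)O3)[C@@H](c1ccc(OC)cc1)O2)[C@H](c1ccc(OC)cc1)O | intermediate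
27 | (E)-1,2-dichlorovinyl ether of 26 (formed in the flask) | CCOC(OCC)C#C[C@@H](c1cc(OCC)cc2c1[C@H](c1cc(OCC)cc3c1[C@@H](c1cc(OC)cc(OC)c1)[C@H](c1ccc(OC)cc1)O3)[C@@H](c1ccc(OC)cc1)O2)[C@H](c1ccc(OC)cc1)O/C(Cl)=C\Cl | intermediate
28 | lithioethynyl ether of 26 (formed in the flask) | CCOC(OCC)C#C[C@@H](c1cc(OCC)cc2c1[C@H](c1cc(OCC)cc3c1[C@@H](c1cc(OC)cc(OC)c1)[C@H](c1ccc(OC)cc1)O3)[C@@H](c1ccc(OC)cc1)O2)[C@H](c1ccc(OC)cc1)OC#C[Li] | intermediate
29 | (1R,2S)-2-(Bf-23)-5,5-diethoxy-1-(ethynyloxy)-1-(4-methoxyphenyl)pent-3-yne | CCOC(OCC)C#C[C@@H](c1cc(OCC)cc2c1[C@H](c1cc(OCC)cc3c1[C@@H](c1cc(OC)cc(OC)c1)[C@H](c1ccc(OC)cc1)O3)[C@@H](c1ccc(OC)cc1)O2)[C@H](c1ccc(OC)cc1)OC#C | intermediate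
30 | (2R,3R)-4-(diethoxymethyl)-3-(Bf-23)-6-ethoxy-2-(4-methoxyphenyl)-2,3-dihydro-1-benzofuran | CCOC(OCC)c1cc(OCC)cc2c1[C@@H](c1cc(OCC)cc3c1[C@H](c1cc(OCC)cc4c1[C@@H](c1cc(OC)cc(OC)c1)[C@H](c1ccc(OC)cc1)O4)[C@@H](c1ccc(OC)cc1)O3)[C@H](c1ccc(OC)cc1)O2 | intermediate
31 | (2R,3R)-3-(Bf-23)-6-ethoxy-2-(4-methoxyphenyl)-2,3-dihydro-1-benzofuran-4-carbaldehyde | O=Cc1cc(OCC)cc2c1[C@@H](c1cc(OCC)cc3c1[C@H](c1cc(OCC)cc4c1[C@@H](c1cc(OC)cc(OC)c1)[C@H](c1ccc(OC)cc1)O4)[C@@H](c1ccc(OC)cc1)O3)[C@H](c1ccc(OC)cc1)O2 | intermediate
32 | diethyl (4-methoxybenzyl)phosphonate | CCOP(=O)(OCC)Cc1ccc(OC)cc1 | starting material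
33 | miyabenol A hexamethyl triethyl ether: (2R,3R)-3-(Bf-23)-6-ethoxy-2-(4-methoxyphenyl)-4-[(E)-2-(4-methoxyphenyl)ethenyl]-2,3-dihydro-1-benzofuran | COc1ccc(/C=C/c2cc(OCC)cc3c2[C@@H](c2cc(OCC)cc4c2[C@H](c2cc(OCC)cc5c2[C@@H](c2cc(OC)cc(OC)c2)[C@H](c2ccc(OC)cc2)O5)[C@@H](c2ccc(OC)cc2)O4)[C@H](c2ccc(OC)cc2)O3)cc1 | intermediate
34 | miyabenol A (units 1 and 3 (2R,3R), unit 2 (2S,3S), E alkene) | Oc1ccc(/C=C/c2cc(O)cc3c2[C@@H](c2cc(O)cc4c2[C@H](c2cc(O)cc5c2[C@@H](c2cc(O)cc(O)c2)[C@H](c2ccc(O)cc2)O5)[C@@H](c2ccc(O)cc2)O4)[C@H](c2ccc(O)cc2)O3)cc1 | target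

## Step count and least certain steps

Total step count: 18. Longest linear sequence: 18 steps (1 to 34); all other materials (2, 5, 11, 32) are commercial.

**Step 15 (key step).** The insertion of 11 may take the opposite orientation and place the ethoxy group next to the acetal. Homo-trimerisation of 11 or dimerisation of 29 may outrun the cross reaction. The benzylic alkynyl ether may rearrange or ionise at the cationic metal before the second alkyne is engaged. The fallback is thermal and uses known reaction types. It sets out from 26, which also avoids step 14. Steglich esterification of 26 with (E)-3-ethoxybut-2-enoic acid (DCC, DMAP) gives the 3-ethoxycrotonate ester F1. LDA and TMSCl at −78 °C deprotonate the γ-methyl group of this vinylogous ester and give the 1-silyloxy-1-alkoxy-3-ethoxybutadiene F2. On heating in toluene, F2 undergoes an intramolecular Diels–Alder reaction with the alkyne. The tether fixes the regiochemistry: the ketene acetal carbon bonds to the proximal alkyne carbon and the methylene terminus to the acetal-bearing carbon. Loss of trimethylsilanol aromatises the adduct, and the fallback comes back to the route at 30.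

**Step 5.** This is the first trial of the unprecedented cyclotrimerisation. The likely failures are regiochemical leakage in the insertion of 11 and consumption of 11 by self-trimerisation while 10 decomposes. The fallback sets out from 7. Esterification with (E)-3-ethoxybut-2-enoic acid gives the 3-ethoxycrotonate ester F3. LDA/TMSCl give the silyloxydiene F4. Heating in toluene brings about the intramolecular Diels–Alder reaction and loss of trimethylsilanol, and an acidic work-up hydrolyses the acetal. The fallback comes back at 13.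

**Step 10.** The large Bf-3 group on C2 of 20 may slow the oxidative coupling, so that the alkynyl ether rearranges or 11 is used up first. The fallback sets out from 17: the 3-ethoxycrotonate ester F5, then the silyloxydiene F6 (LDA, TMSCl), then intramolecular Diels–Alder reaction in hot toluene with loss of trimethylsilanol and acidic work-up. It comes back at 22.

**Step 13 (also steps 3 and 8).** The allenylpalladium or allenylindium may lose configurational integrity at its aryl-substituted terminus. Ethoxide may be eliminated from 25, whose metal-bearing carbon carries the acetal. The addition to an aromatic aldehyde may be only weakly anti-selective or may give allenyl carbinols. The fallback replaces indium by boron and sets out from 23. Methyl chloroformate and pyridine give the methyl carbonate F7. Copper-catalysed anti SN2′ borylation (CuOtBu, Xantphos, B2pin2, THF) gives the (aS)-allenyl pinacol boronate F8, which can be isolated and checked. Heating F8 with 5 effects allenylboration through a closed six-membered transition state, with the same chirality transfer and anti outcome, and the fallback comes back at 26.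

**Step 14 (also steps 4 and 9).** The potassium alkoxide of 26 may fragment by retro-addition to 5 and a doubly stabilised propargyl anion. Base may isomerise the alkyne to an allene at the benzylic, propargylic C–H. The product may rearrange on warming. The fallback avoids the potassium alkoxide and sets out from 26. Acetic formic anhydride and pyridine give the formate F9. Dibromo-olefination of the formyl group (CBr4, PPh3, a Corey–Fuchs-type step) gives the 2,2-dibromovinyl ether F10. n-BuLi at −78 °C (Fritsch–Buttenberg–Wiechell rearrangement) and a methanol quench give the ethynyl ether, and the fallback comes back at 29.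

**Step 18.** The Lewis acid may ionise C2–O bonds, with ring opening or epimerisation. The activated stilbene may be attacked by C5 of unit 2 in a Friedel–Crafts closure. The ethyl ethers may cleave incompletely. The fallback dealkylates before the alkene exists and ends with fluoride. It sets out from 31. BCl3/n-Bu4NI on the aldehyde, whose formyl group deactivates ring A, gives the octaphenol aldehyde F11. TBSCl and imidazole give the octakis(tert-butyldimethylsilyl) ether F12. Horner–Wadsworth–Emmons reaction with diethyl [4-(tert-butyldimethylsilyloxy)benzyl]phosphonate (NaHMDS, THF) gives the nonasilyl ether of miyabenol A F13. TBAF buffered with acetic acid removes the silyl groups, and the fallback comes back at 34.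

## Further compounds

F1 | step 15 | (E)-3-ethoxybut-2-enoate ester of 26 | CCOC(OCC)C#C[C@@H](c1cc(OCC)cc2c1[C@H](c1cc(OCC)cc3c1[C@@H](c1cc(OC)cc(OC)c1)[C@H](c1ccc(OC)cc1)O3)[C@@H](c1ccc(OC)cc1)O2)[C@H](c1ccc(OC)cc1)OC(=O)/C=C(\C)OCC
F2 | step 15 | 3-ethoxy-1-(trimethylsilyloxy)buta-1,3-dien-1-yl ether of 26 (mixture of ketene acetal isomers) | CCOC(OCC)C#C[C@@H](c1cc(OCC)cc2c1[C@H](c1cc(OCC)cc3c1[C@@H](c1cc(OC)cc(OC)c1)[C@H](c1ccc(OC)cc1)O3)[C@@H](c1ccc(OC)cc1)O2)[C@H](c1ccc(OC)cc1)OC(O[Si](C)(C)C)=CC(OCC)=C
F3 | step 5 | (E)-3-ethoxybut-2-enoate ester of 7 | CCOC(OCC)C#C[C@@H](c1cc(OC)cc(OC)c1)[C@H](c1ccc(OC)cc1)OC(=O)/C=C(\C)OCC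
F4 | step 5 | 3-ethoxy-1-(trimethylsilyloxy)buta-1,3-dien-1-yl ether of 7 (mixture of ketene acetal isomers) | CCOC(OCC)C#C[C@@H](c1cc(OC)cc(OC)c1)[C@H](c1ccc(OC)cc1)OC(O[Si](C)(C)C)=CC(OCC)=C
F5 | step 10 | (E)-3-ethoxybut-2-enoate ester of 17 | CCOC(OCC)C#C[C@H](c1cc(OCC)cc2c1[C@@H](c1cc(OC)cc(OC)c1)[C@H](c1ccc(OC)cc1)O2)[C@@H](c1ccc(OC)cc1)OC(=O)/C=C(\C)OCC
F6 | step 10 | 3-ethoxy-1-(trimethylsilyloxy)buta-1,3-dien-1-yl ether of 17 (mixture of ketene acetal isomers) | CCOC(OCC)C#C[C@H](c1cc(OCC)cc2c1[C@@H](c1cc(OC)cc(OC)c1)[C@H](c1ccc(OC)cc1)O2)[C@@H](c1ccc(OC)cc1)OC(O[Si](C)(C)C)=CC(OCC)=C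
F7 | step 13 | (1R)-1-(Bf-23)-4,4-diethoxybut-2-yn-1-yl methyl carbonate | CCOC(OCC)C#C[C@H](c1cc(OCC)cc2c1[C@H](c1cc(OCC)cc3c1[C@@H](c1cc(OC)cc(OC)c1)[C@H](c1ccc(OC)cc1)O3)[C@@H](c1ccc(OC)cc1)O2)OC(=O)OC
F8 | step 13 | (aS)-2-[4-(Bf-23)-1,1-diethoxybuta-2,3-dien-2-yl]-4,4,5,5-tetramethyl-1,3,2-dioxaborolane | CCOC(OCC)C(B1OC(C)(C)C(C)(C)O1)=[C@]=C(c1cc(OCC)cc2c1[C@H](c1cc(OCC)cc3c1[C@@H](c1cc(OC)cc(OC)c1)[C@H](c1ccc(OC)cc1)O3)[C@@H](c1ccc(OC)cc1)O2)[H]
F9 | step 14 | formate ester of 26 | CCOC(OCC)C#C[C@@H](c1cc(OCC)cc2c1[C@H](c1cc(OCC)cc3c1[C@@H](c1cc(OC)cc(OC)c1)[C@H](c1ccc(OC)cc1)O3)[C@@H](c1ccc(OC)cc1)O2)[C@H](c1ccc(OC)cc1)OC=O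
F10 | step 14 | 2,2-dibromovinyl ether of 26 | CCOC(OCC)C#C[C@@H](c1cc(OCC)cc2c1[C@H](c1cc(OCC)cc3c1[C@@H](c1cc(OC)cc(OC)c1)[C@H](c1ccc(OC)cc1)O3)[C@@H](c1ccc(OC)cc1)O2)[C@H](c1ccc(OC)cc1)OC=C(Br)Br
F11 | step 18 | octaphenol aldehyde (31 with its five methyl and three ethyl ethers cleaved) | O=Cc1cc(O)cc2c1[C@@H](c1cc(O)cc3c1[C@H](c1cc(O)cc4c1[C@@H](c1cc(O)cc(O)c1)[C@H](c1ccc(O)cc1)O4)[C@@H](c1ccc(O)cc1)O3)[C@H](c1ccc(O)cc1)O2
F12 | step 18 | octakis(tert-butyldimethylsilyl) ether of F11 | O=Cc1cc(O[Si](C)(C)C(C)(C)C)cc2c1[C@@H](c1cc(O[Si](C)(C)C(C)(C)C)cc3c1[C@H](c1cc(O[Si](C)(C)C(C)(C)C)cc4c1[C@@H](c1cc(O[Si](C)(C)C(C)(C)C)cc(O[Si](C)(C)C(C)(C)C)c1)[C@H](c1ccc(O[Si](C)(C)C(C)(C)C)cc1)O4)[C@@H](c1ccc(O[Si](C)(C)C(C)(C)C)cc1)O3)[C@H](c1ccc(O[Si](C)(C)C(C)(C)C)cc1)O2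
F13 | step 18 | nonakis(tert-butyldimethylsilyl) ether of miyabenol A | CC(C)(C)[Si](C)(C)Oc1ccc(/C=C/c2cc(O[Si](C)(C)C(C)(C)C)cc3c2[C@@H](c2cc(O[Si](C)(C)C(C)(C)C)cc4c2[C@H](c2cc(O[Si](C)(C)C(C)(C)C)cc5c2[C@@H](c2cc(O[Si](C)(C)C(C)(C)C)cc(O[Si](C)(C)C(C)(C)C)c2)[C@H](c2ccc(O[Si](C)(C)C(C)(C)C)cc2)O5)[C@@H](c2ccc(O[Si](C)(C)C(C)(C)C)cc2)O4)[C@H](c2ccc(O[Si](C)(C)C(C)(C)C)cc2)O3)cc1
A1 | alternative 1 | ring-C (E)-alkenyl pinacol boronate | O(Cc1ccccc1)c1cc(OC)cc(OCOC)c1/C=C/B1OC(C)(C)C(C)(C)O1
A2 | alternative 1 | 4-methoxyphenyllithium | [Li]c1ccc(OC)cc1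
A3 | alternative 1 | 3,5-dimethoxyphenyl trifluoromethanesulfonate | COc1cc(OC)cc(OS(=O)(=O)C(F)(F)F)c1
A4 | alternative 1 | secondary pinacol boronic ester from the conjunctive coupling | O(Cc1ccccc1)c1cc(OC)cc(OCOC)c1[C@@H](c1cc(OC)cc(OC)c1)[C@@H](c1ccc(OC)cc1)B1OC(C)(C)C(C)(C)O1
A5 | alternative 2 | (2S)-5-(benzyloxy)-7-methoxy-2-(4-methoxyphenyl)chroman-4-one (protected naringenin) | O=C1C[C@@H](c2ccc(OC)cc2)Oc2cc(OC)cc(OCc3ccccc3)c12
A6 | alternative 2 | methyl (2S,3S)-4-(benzyloxy)-6-methoxy-2-(4-methoxyphenyl)-2,3-dihydro-1-benzofuran-3-carboxylate | O(Cc1ccccc1)c1cc(OC)cc2c1[C@H](C(=O)OC)[C@@H](c1ccc(OC)cc1)O2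
A7 | alternative 3 | tris(3-aryl-2,3-dihydrobenzofuran-2-carboxylic acid), drawn trans (C2 configuration is lost on decarboxylation) | O(Cc1ccccc1)c1cc(OC)cc2c1[C@@H](c1cc(OC)cc3c1[C@H](c1cc(OC)cc4c1[C@@H](c1cc(OC)cc(OC)c1)[C@H](C(=O)O)O4)[C@@H](C(=O)O)O3)[C@H](C(=O)O)O2
A8 | alternative 3 | 4-iodoanisole | COc1ccc(I)cc1
A9 | alternative 3 | octa-O-methyl tris(dihydrobenzofuran) with benzyloxy at C4 of unit 1 | O(Cc1ccccc1)c1cc(OC)cc2c1[C@@H](c1cc(OC)cc3c1[C@H](c1cc(OC)cc4c1[C@@H](c1cc(OC)cc(OC)c1)[C@H](c1ccc(OC)cc1)O4)[C@@H](c1ccc(OC)cc1)O3)[C@H](c1ccc(OC)cc1)O2
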